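The route rests on disconnecting the furanone between its α-carbon C3 and the lactone carbonyl C2 (ring atoms O1, C2, C3, C4, C5). The precursor is an open-chain iodoalkene in which the allylic oxygen O1 on C5, cis to iodine across C3=C4, already carries C2 as a phenyl carbonate. Iodine–lithium exchange then closes the five-membered ring in one anionic 5-exo-trig acyl substitution, exploiting that cis C3/C5–O1 relationship. A catalytic asymmetric iodo-aldol coupling sets the carbinol centre and the iodoalkene geometry together, anti-carbomagnesiation of propargyl alcohol fixes the trisubstituted alkene, and (+)-sclareolide supplies the decalin.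

Key step: step 12

Remark: Dec denotes the (4aS,8aS)-2,5,5,8a-tetramethyl-3,4,4a,5,6,7,8,8a-octahydronaphthalen-1-yl group, TBSO the tert-butyldimethylsilyloxy group; furanone atoms are O1, C2 (carbonyl), C3, C4, C5.
Assumption: the (S)-configured oxazaborolidinium catalyst of step 8 is taken to leave the Si face of the bound aldehyde open; should the opposite sense be found, its enantiomer serves.

Step 1
Reactants: 1 (+)-sclareolide
Product: 2 methyl 2-Dec-acetate
Conditions: conc. H2SO4 (cat.), MeOH, reflux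
Reagents that add atoms: methanol, CO
Why: Acid-mediated E1 opening of the lactone at the tertiary C8–O bond followed by loss of H9 should give the thermodynamically preferred tetrasubstituted C8=C9 alkene while Fischer esterification traps the freed acid, and the C5 and C10 centres are not involved.

Step 2
Reactants: 2 methyl 2-Dec-acetate
Product: 3 2-Dec-ethanol
Conditions: LiAlH4, THF, 0 °C
Reagents that add atoms: none
Why: LiAlH4 reduction of the ester gives the primary alcohol and leaves the unactivated tetrasubstituted alkene untouched.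

Step 3
Reactants: 3 2-Dec-ethanol
Product: 4 2-Dec-ethyl bromide
Conditions: CBr4, PPh3, CH2Cl2, 0 °C
Reagents that add atoms: tetrabromomethane, BrC(Br)(Br)Br
Why: The Appel reaction replaces the primary hydroxyl by bromide through SN2 displacement of the oxyphosphonium under neutral conditions that spare the acid-sensitive alkene.

Step 4
Reactants: 4 2-Dec-ethyl bromide; 5 propargyl alcohol
Product: 9 (Z)-3-iodo-2-(2-Dec-ethyl)prop-2-en-1-ol, via Grignard reagent 6 (not isolated), via bromomagnesium propynolate 7 (not isolated), via alkenylmagnesium chelate 8 (not isolated)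
Conditions: Mg, Et2O, reflux; 5 pre-metalated with EtMgBr (1.0 equiv), Et2O, 0 °C; combined, CuI (10 mol %), 0 °C to rt; then I2, THF, −20 °C; aq. NH4Cl
Reagents that add atoms: iodine, [I][I]
Why: Copper-catalysed anti-carbomagnesiation of the propargylic alkoxide places the alkyl group on the internal alkyne carbon and magnesium on the terminal one inside a five-membered oxygen–magnesium chelate, so iodinolysis with retention gives the trisubstituted alkene with iodine cis to CH2OH.

Step 5
Reactants: 9 (Z)-3-iodo-2-(2-Dec-ethyl)prop-2-en-1-ol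
Product: 10 TBS ether of 9
Conditions: TBSCl, imidazole, DMF, rt
Reagents that add atoms: tert-butyldimethylsilyl chloride, CC(C)(C)[Si](C)(C)Cl
Why: Imidazole-promoted silylation protects the primary allylic alcohol as its TBS ether for the organolithium chemistry that follows.

Step 6
Reactants: 10 TBS ether of 9; 11 ethylene oxide
Product: 13 (Z)-4-(TBSO-methyl)-6-Dec-hex-3-en-1-ol, via alkenyllithium 12 (not isolated)
Conditions: t-BuLi (2.1 equiv), Et2O, −78 °C; then 11, BF3·OEt2, −78 °C
Reagents that add atoms: none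
Why: Iodine–lithium exchange occurs with retention of alkene geometry and the alkenyllithium opens BF3-activated oxirane by SN2 attack at −78 °C (epoxide opening), a temperature at which 1,4 migration of silicon from oxygen to carbon should not compete.

Step 7
Reactants: 13 (Z)-4-(TBSO-methyl)-6-Dec-hex-3-en-1-ol
Product: 14 (Z)-4-(TBSO-methyl)-6-Dec-hex-3-enal
Conditions: Dess–Martin periodinane, NaHCO3, CH2Cl2, 0 °C; used crude
Reagents that add atoms: none
Why: Buffered Dess–Martin oxidation stops at the aldehyde under near-neutral conditions, so the β,γ-alkene should not move into conjugation and its geometry is kept.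

Step 8
Reactants: 14 (Z)-4-(TBSO-methyl)-6-Dec-hex-3-enal; 15 ethyl propiolate
Product: 18 ethyl (3R,5Z)-3-hydroxy-2-[(Z)-iodomethylidene]-6-(TBSO-methyl)-8-Dec-oct-5-enoate, via silyl iodoallenolate 16 (not isolated), via trimethylsilyl ether 17 (not isolated)
Conditions: TMSI (1.2 equiv), (S)-3,3-diphenyl-1-(2-methylphenyl)hexahydropyrrolo[1,2-c][1,3,2]oxazaborole·HNTf2 (20 mol %), CH2Cl2, −78 °C; then 1 M HCl, THF, 0 °C
Reagents that add atoms: iodotrimethylsilane, C[Si](C)(C)I
Why: Conjugate addition of iodide from TMSI to 15 gives the silyl iodoallenolate 16, which adds in a Mukaiyama-type aldol step (β-iodo Morita–Baylis–Hillman three-component coupling) to the aldehyde held on the chiral oxazaborolidinium cation, so that catalyst-controlled Si-face attack should set the R carbinol while kinetic C–C bond formation leaves iodine cis to the ester.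

Step 9
Reactants: 18 hydroxy ester
Product: 19 ethyl (3R,5Z)-3-(TBSO)-2-[(Z)-iodomethylidene]-6-(TBSO-methyl)-8-Dec-oct-5-enoate
Conditions: TBSOTf, 2,6-lutidine, CH2Cl2, −78 to 0 °C
Reagents that add atoms: tert-butyldimethylsilyl trifluoromethanesulfonate, CC(C)(C)[Si](C)(C)OS(=O)(=O)C(F)(F)F
Why: Silyl triflate with a hindered pyridine base silylates the secondary allylic alcohol at low temperature without touching the vinylic iodide or the ester.

Step 10
Reactants: 19 bis-silyl ester
Product: 20 (3R,5Z)-3-(TBSO)-2-[(E)-iodomethylidene]-6-(TBSO-methyl)-8-Dec-oct-5-en-1-ol (iodine cis to C1H2OH)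
Conditions: i-Bu2AlH (DIBAL-H, 2.5 equiv), CH2Cl2, −78 °C
Reagents that add atoms: none
Why: i-Bu2AlH reduces the conjugated ester by 1,2-addition to the allylic alcohol (ester reduction) without touching the vinylic iodide or the silyl ethers, so the new CH2OH stays cis to iodine.

Step 11
Reactants: 20 allylic alcohol; 21 phenyl chloroformate
Product: 22 phenyl carbonate of 20
Conditions: pyridine, CH2Cl2, 0 °C
Reagents that add atoms: none
Why: Acylation of the primary allylic alcohol by the chloroformate (carbonate formation) places the future lactone carbonyl C2 on the oxygen that is cis to iodine.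

Step 12
Reactants: 22 phenyl carbonate of 20
Product: 25 4-[(1R,3Z)-1-(TBSO)-4-(TBSO-methyl)-6-Dec-hex-3-enyl]furan-2(5H)-one, via alkenyllithium 23 (not isolated), via tetrahedral lithium alkoxide 24 (not isolated)
Conditions: t-BuLi (2.05 equiv), Et2O, −100 to −78 °C; then AcOH, −78 °C
Reagents that add atoms: none
Why: t-BuLi exchanges the vinylic iodine for lithium with retention, so C3 becomes a configurationally fixed carbanion held cis to the C5 oxymethylene and five atoms away from the carbonate carbonyl C2. Attack of C3 on C2 (anionic 5-exo-trig acyl substitution) forms the C3–C2 bond and thereby closes the O1–C2–C3–C4–C5 ring as the tetrahedral alkoxide 24, which expels phenoxide, the best leaving group on C2, so the new ring is kept and the furanone results. The closest known reaction type is the Parham cyclization, halogen–lithium exchange followed by intramolecular acylation, together with the closure of alkenyllithiums onto tethered esters and amides. No stereocentre is created, the silylated carbinol centre is not touched, and the alkene geometry fixed in step 8 is what permits closure, since the oxygen on the carbinol carbon lies trans to C3 and cannot be reached. The step needs exchange to outrun addition of t-BuLi to the carbonate, which the very fast iodine–lithium exchange at −100 °C and the bulk of the base should secure, while the second equivalent of t-BuLi destroys the t-BuI formed.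

Step 13
Reactants: 25 bis-silyl furanone
Product: 26 4-[(1R,3Z)-1-hydroxy-4-(hydroxymethyl)-6-Dec-hex-3-enyl]furan-2(5H)-one (CNP0224983.2)
Conditions: HF·pyridine, pyridine, THF, 0 °C to rt
Reagents that add atoms: none
Why: Buffered HF·pyridine cleaves both silyl ethers (fluoride-mediated desilylation) without acid- or base-induced change at the furanone, the carbinol centre or the alkenes.

Compound list
1 | (+)-sclareolide, (3aR,5aS,9aS,9bR)-3a,6,6,9a-tetramethyldecahydronaphtho[2,1-b]furan-2(1H)-one | CC1(C)CCC[C@@]2(C)[C@H]1CC[C@@]1(C)OC(=O)C[C@@H]12 | starting material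
2 | methyl 2-Dec-acetate | CC1=C(CC(=O)OC)[C@@]2(C)CCCC(C)(C)[C@@H]2CC1 | intermediate
3 | 2-Dec-ethanol | CC1=C(CCO)[C@@]2(C)CCCC(C)(C)[C@@H]2CC1 | intermediate
4 | 2-Dec-ethyl bromide | CC1=C(CCBr)[C@@]2(C)CCCC(C)(C)[C@@H]2CC1 | intermediate
5 | propargyl alcohol (prop-2-yn-1-ol) | C#CCO | starting material
6 | (2-Dec-ethyl)magnesium bromide | CC1=C(CC[Mg]Br)[C@@]2(C)CCCC(C)(C)[C@@H]2CC1 | intermediate
7 | bromomagnesium prop-2-yn-1-olate | C#CCO[Mg]Br | intermediate
8 | (Z)-alkenylmagnesium bromide BrMg–CH=C(CH2CH2Dec)CH2OMgBr, carbon-bound Mg cis to CH2O | CC1=C(CC/C(CO[Mg]Br)=C/[Mg]Br)[C@@]2(C)CCCC(C)(C)[C@@H]2CC1 | intermediate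
9 | (Z)-3-iodo-2-(2-Dec-ethyl)prop-2-en-1-ol, iodine cis to CH2OH | CC1=C(CC/C(CO)=C/I)[C@@]2(C)CCCC(C)(C)[C@@H]2CC1 | intermediate
10 | tert-butyl{[(Z)-3-iodo-2-(2-Dec-ethyl)prop-2-enyl]oxy}dimethylsilane | CC1=C(CC/C(CO[Si](C)(C)C(C)(C)C)=C/I)[C@@]2(C)CCCC(C)(C)[C@@H]2CC1 | intermediate
11 | ethylene oxide (oxirane) | C1CO1 | starting material
12 | (Z)-alkenyllithium from 10, lithium cis to CH2OTBS | CC1=C(CC/C(CO[Si](C)(C)C(C)(C)C)=C/[Li])[C@@]2(C)CCCC(C)(C)[C@@H]2CC1 | intermediate
13 | (Z)-4-(TBSO-methyl)-6-Dec-hex-3-en-1-ol | CC1=C(CC/C(CO[Si](C)(C)C(C)(C)C)=C/CCO)[C@@]2(C)CCCC(C)(C)[C@@H]2CC1 | intermediate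
14 | (Z)-4-(TBSO-methyl)-6-Dec-hex-3-enal | CC1=C(CC/C(CO[Si](C)(C)C(C)(C)C)=C/CC=O)[C@@]2(C)CCCC(C)(C)[C@@H]2CC1 | intermediate
15 | ethyl propiolate | C#CC(=O)OCC | starting material
16 | 1-ethoxy-3-iodo-1-(trimethylsilyloxy)propa-1,2-diene | CCOC(O[Si](C)(C)C)=C=CI | intermediate
17 | trimethylsilyl ether of 18, (3R,5Z), iodine cis to the ester | CC1=C(CC/C(CO[Si](C)(C)C(C)(C)C)=C/C[C@@H](O[Si](C)(C)C)/C(=C/I)C(=O)OCC)[C@@]2(C)CCCC(C)(C)[C@@H]2CC1 | intermediate
18 | ethyl (3R,5Z)-3-hydroxy-2-[(Z)-iodomethylidene]-6-(TBSO-methyl)-8-Dec-oct-5-enoate | CC1=C(CC/C(CO[Si](C)(C)C(C)(C)C)=C/C[C@@H](O)/C(=C/I)C(=O)OCC)[C@@]2(C)CCCC(C)(C)[C@@H]2CC1 | intermediate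
19 | ethyl (3R,5Z)-3-(TBSO)-2-[(Z)-iodomethylidene]-6-(TBSO-methyl)-8-Dec-oct-5-enoate | CC1=C(CC/C(CO[Si](C)(C)C(C)(C)C)=C/C[C@@H](O[Si](C)(C)C(C)(C)C)/C(=C/I)C(=O)OCC)[C@@]2(C)CCCC(C)(C)[C@@H]2CC1 | intermediate
20 | (3R,5Z)-3-(TBSO)-2-[(E)-iodomethylidene]-6-(TBSO-methyl)-8-Dec-oct-5-en-1-ol, iodine cis to C1H2OH | CC1=C(CC/C(CO[Si](C)(C)C(C)(C)C)=C/C[C@@H](O[Si](C)(C)C(C)(C)C)/C(=C/I)CO)[C@@]2(C)CCCC(C)(C)[C@@H]2CC1 | intermediate
21 | phenyl chloroformate | O=C(Cl)Oc1ccccc1 | starting material
22 | phenyl carbonate of 20 at the primary oxygen, iodine cis to CH2OCO2Ph | CC1=C(CC/C(CO[Si](C)(C)C(C)(C)C)=C/C[C@@H](O[Si](C)(C)C(C)(C)C)/C(=C/I)COC(=O)Oc2ccccc2)[C@@]2(C)CCCC(C)(C)[C@@H]2CC1 | intermediate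
23 | alkenyllithium from 22, lithium on C3 cis to CH2OCO2Ph | CC1=C(CC/C(CO[Si](C)(C)C(C)(C)C)=C/C[C@@H](O[Si](C)(C)C(C)(C)C)/C(=C/[Li])COC(=O)Oc2ccccc2)[C@@]2(C)CCCC(C)(C)[C@@H]2CC1 | intermediate
24 | lithium 4-[(1R,3Z)-1-(TBSO)-4-(TBSO-methyl)-6-Dec-hex-3-enyl]-2-phenoxy-2,5-dihydrofuran-2-olate, configuration at the transient C2 not defined | CC1=C(CC/C(CO[Si](C)(C)C(C)(C)C)=C/C[C@@H](O[Si](C)(C)C(C)(C)C)C2=CC(O[Li])(Oc3ccccc3)OC2)[C@@]2(C)CCCC(C)(C)[C@@H]2CC1 | intermediate
25 | 4-[(1R,3Z)-1-(TBSO)-4-(TBSO-methyl)-6-Dec-hex-3-enyl]furan-2(5H)-one | CC1=C(CC/C(CO[Si](C)(C)C(C)(C)C)=C/C[C@@H](O[Si](C)(C)C(C)(C)C)C2=CC(=O)OC2)[C@@]2(C)CCCC(C)(C)[C@@H]2CC1 | intermediate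
26 | 4-[(1R,3Z)-1-hydroxy-4-(hydroxymethyl)-6-Dec-hex-3-enyl]furan-2(5H)-one (CNP0224983.2) | CC1=C(CC/C(=C/C[C@@H](O)C2=CC(=O)OC2)CO)[C@@]2(C)CCCC(C)(C)[C@@H]2CC1 | target

Total step count: 13. Longest linear sequence: 13 steps (1 to 26).

Steps most likely to fail

1. Step 12 (key step). What may go wrong: addition of t-BuLi to the carbonate carbonyl before the exchange, or proton capture by the alkenyllithium before it reaches C2. Fallback: setting out from alcohol 20, the same ring is closed by palladium-catalysed carbonylative lactonisation (Pd(PPh3)2Cl2, CO 1 atm, Et3N, DMF, 60 °C). Oxidative addition at the C3–I bond, CO insertion and capture of the acyl palladium by the cis CH2OH should give 25 directly, where the route is rejoined; no new compound is made.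

2. Step 8. What may go wrong: low facial selectivity at the aldehyde, drift of the β,γ-alkene into conjugation under the Lewis acid, or silyl ether cleavage by TMSI. Fallback: setting out from aldehyde 14, an uncatalysed MgI2-promoted iodo-aldol coupling with 15 (CH2Cl2, 0 °C) should give ethyl (5Z)-3-hydroxy-2-[(Z)-iodomethylidene]-6-(TBSO-methyl)-8-Dec-oct-5-enoate as both carbinol epimers F1. Dess–Martin oxidation then gives ethyl (5Z)-2-[(Z)-iodomethylidene]-3-oxo-6-(TBSO-methyl)-8-Dec-oct-5-enoate F2. Corey–Bakshi–Shibata reduction ((S)-1-methyl-3,3-diphenylhexahydropyrrolo[1,2-c][1,3,2]oxazaborole, catecholborane, toluene, −78 °C), with the alkenyl group as the large substituent, should return the R carbinol 18.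

3. Step 1. What may go wrong: proton loss from the C8 cation towards C7 or the C8 methyl group, giving alkene regioisomers that are hard to separate. Fallback: setting out from 1, LiAlH4 reduction gives (1R,2R,4aS,8aS)-1-(2-hydroxyethyl)-2,5,5,8a-tetramethyldecahydronaphthalen-2-ol F3. Acetylation of the primary hydroxyl (Ac2O, pyridine, 0 °C) gives the 2-acetoxyethyl tertiary alcohol F4. Dehydration of the tertiary alcohol with PPh3 and iodine (CH2Cl2, rt), which favours the most substituted alkene, gives 2-Dec-ethyl acetate F5. Methanolysis (K2CO3, MeOH) returns alcohol 3.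

Further compounds
F0 | step 12 | none | none
F1 | step 8 | ethyl (5Z)-3-hydroxy-2-[(Z)-iodomethylidene]-6-(TBSO-methyl)-8-Dec-oct-5-enoate, both C3 epimers | CC1=C(CC/C(CO[Si](C)(C)C(C)(C)C)=C/CC(O)/C(=C/I)C(=O)OCC)[C@@]2(C)CCCC(C)(C)[C@@H]2CC1
F2 | step 8 | ethyl (5Z)-2-[(Z)-iodomethylidene]-3-oxo-6-(TBSO-methyl)-8-Dec-oct-5-enoate | CC1=C(CC/C(CO[Si](C)(C)C(C)(C)C)=C/CC(=O)/C(=C/I)C(=O)OCC)[C@@]2(C)CCCC(C)(C)[C@@H]2CC1
F3 | step 1 | (1R,2R,4aS,8aS)-1-(2-hydroxyethyl)-2,5,5,8a-tetramethyldecahydronaphthalen-2-ol | CC1(C)CCC[C@@]2(C)[C@H]1CC[C@@](C)(O)[C@@H]2CCO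
F4 | step 1 | 2-[(1R,2R,4aS,8aS)-2-hydroxy-2,5,5,8a-tetramethyldecahydronaphthalen-1-yl]ethyl acetate | CC1(C)CCC[C@@]2(C)[C@H]1CC[C@@](C)(O)[C@@H]2CCOC(C)=O
F5 | step 1 | 2-Dec-ethyl acetate | CC1=C(CCOC(C)=O)[C@@]2(C)CCCC(C)(C)[C@@H]2CC1
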